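## Structural features

The target is a chroman-4-one. Benzene ring A (C4a to C8a) is fused along C4a–C8a to the dihydropyranone ring B (O1, C2, C3, C4). Ring A carries a free phenol at C6 (para to O1) and bromine at C7, while C5 and C8 are unsubstituted. C2 is the only stereocentre: a fully substituted ether carbon of R configuration bearing a methyl group and a 4-hydroxy-4-methylpentyl chain that ends in a tertiary alcohol. No stereocentre stands next to it, so only absolute control is required.

The fragile elements are these. The β-aryloxy ketone O1–C2–C3–C4=O can open by retro-oxa-Michael elimination under base and reclose with loss of configuration at C2. The tertiary alcohol can dehydrate under strong acid. The aryl bromide is sensitive to reductants, organolithiums and warm zerovalent palladium. Ring A becomes oxidisable once the C6 hydroxyl is free.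

The real difficulty is to build the tetrasubstituted C2–O1 centre as one enantiomer and then close ring B at the ketone oxidation level without ionising or enolising through that centre. The key step uses the position of the C3–C4 bond between quaternary C2 and the aryl ketone carbon. C2 can carry a vinyl group whose inner carbon becomes C3, and C4 can be the substituted carbon of an aryl silyl enol ether, so alkene metathesis closes ring B directly as the enol ether of the ketone.

## Logic of the disconnections

**14 ⇒ 13.** Three O–Si bonds are restored: at the C4 enol oxygen, the C6 phenol oxygen and the tertiary chain oxygen. The ketone is kept as the enol ether that the ring closure delivers, and both hydroxyls stay masked through the earlier steps. The skeleton is unchanged, but the end game becomes a single unmasking. The forward step must use buffered fluoride, so that the enolate freed across C3–C4 is protonated before it can expel O1 from C2.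

**13 ⇒ 12.** The C3=C4 double bond is cut and each carbon receives a terminal CH2. This bond is chosen because cutting it leaves all four substituents of C2 in place and opens ring B to an acyclic aryl ether carrying two alkenes. The forward step needs a ruthenium carbene that accepts a 1,1-disubstituted enol ether, a substrate with no third alkene, and a temperature low enough to spare the tertiary allyl aryl ether.

**12 ⇒ 11.** The enol O–Si bond is cut, returning the aryl methyl ketone. The gain is a stable, purifiable ketone as the product of fragment union. The forward step must enolise the methyl ketone under conditions that do not ionise the tertiary allylic C2–O1 bond.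

**11 ⇒ 5 + 10.** The O1–C2 bond is cut with allylic transposition, so that C2 becomes C3 of an E-configured allylic carbonate. This joins the two halves and creates the only stereocentre in the same event. The forward step requires a chiral palladium catalyst that gives attack at the more substituted allyl terminus on one face, a phenol that is free only at the chelated position, a masked chain oxygen and an untouched C–Br bond.

**10 ⇒ 9 ⇒ 8 ⇒ 6 + 7.** The chain O–Si bond, the C7–O bond (returning the distal alkene) and the carbonate O–C(=O) bond are cut in turn. This maps the fragment onto the intact ten-carbon skeleton of 6, whose E alkene is the geometry the allylation needs. The forward hydration must select the distal alkene over the allylic one.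

**5 ⇒ 4 ⇒ 3 ⇒ 1 + 2.** The aryl O–Si bond, two O–CH3 bonds and the aryl–acyl bond C4a–C4 are cut. The substitution pattern of ring A is then fully contained in 1. The forward acylation must go para to bromine, and the later monosilylation must distinguish the two phenols through the hydrogen bond of one of them to the ketone.

## Other disconnections considered

**Alternative 1:** The cut removes O1–C8a and C4–C4a, so ring B would come from a tertiary alcohol tethered para to a phenol.

- **Forward key step.** (R)-Linalool A1 would be joined through its vinyl group (9-BBN hydroboration, then B-alkyl Suzuki coupling with a para-iodophenol derivative) to give phenol A2. PhI(OAc)2 would oxidise A2 to the five-membered spiro ether A3, forming O1–C8a. BF3·OEt2 would then move C4 to the neighbouring ring carbon, expanding to ring B and giving chromanol A4.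
- **In favour.** The stereocentre is bought, and the C2–O1 bond is never broken by design. On this point the alternative is better than the chosen plan, which depends on catalyst-controlled enantioselectivity. The C6 oxygen also arises naturally from the phenol.
- **Against.** The dienone of A3 is unsymmetrical because of the bromine. C4 can migrate to either β-carbon, only migration away from bromine gives the 7-bromo pattern, and little in the structure enforces that choice. The Lewis acid could also ionise the tertiary C2–O1 bond of A3, a fragmentation driven by aromatisation that would erase the configuration, and the trisubstituted alkene is a cation trap.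
- **Comparison.** Structurally, A4 has neither the C4 ketone nor the hydrated chain. Phenol protection, benzylic oxidation beside allylic C–H bonds, Markovnikov hydration and deprotection would follow, against one step after the chosen key step. Mechanistically, a cationic 1,2-shift with two competing termini is harder to steer than a tether-directed metathesis. In step count the alternative is about equal up to its key step and clearly longer after it.

**Alternative 2:** The cut removes O1–C2 and C1′–C2′.

- **Forward key step.** Phenol A5 and but-3-en-2-one A6 would react under Pd(OCOCF3)2, a chiral binaphthyl bis(oxazoline) and a quinone reoxidant. Enantioselective oxypalladation of the 1,1-disubstituted alkene closes ring B. The resulting alkylpalladium has no β-hydrogen, so it inserts A6 and eliminates to enone A7. A7 has the S descriptor because the enone chain outranks C3, although C2 is arranged in space as in the target.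
- **In favour.** One operation builds ring B, the stereocentre and a chain C–C bond. That is more bond formation per step than the metathesis, and on that count the alternative is better.
- **Against.** C4 arrives as CH2, so a benzylic oxidation of an electron-rich chroman is still needed. The chain needs methyl addition and alkene saturation without hydrogenolysis of the C–Br bond. Every turnover generates zerovalent palladium next to an aryl bromide. A5 itself takes several steps.
- **Comparison.** Structurally, one more skeletal bond is formed but two oxidation-level corrections remain. Mechanistically, both plans rest on catalyst-controlled creation of C2 and are equals there. In step count, four or five steps would follow A7 against one after 13.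

**Alternative 3:** The cut removes C2–C3.

- **Forward key step.** Diazoketone A8, an aryl ether of an (R)-configured secondary carbinol, would be decomposed by Rh2(OAc)4. The carbenoid carbon C3 inserts into the methine C–H bond next to O1 with retention, closing ring B and giving chromanone A9.
- **In favour.** The C4 ketone is delivered directly, which equals the chosen plan in oxidation-level economy. The stereocentre derives from a secondary alcohol that is easy to obtain enantiopure, which is better than creating a tetrasubstituted centre by asymmetric catalysis. No light-sensitive 2H-chromene is passed through.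
- **Against.** A8 requires diazomethane A10 or an equivalent, which is a real hazard. The lone pair of O1 sits next to the carbenoid and can form an oxonium ylide that collapses to a five-membered ring. The hindered methine must also compete with that pathway.
- **Comparison.** Structurally, the endgame is the same single deprotection. Mechanistically, it is concerted insertion with a competing ylide path against metathesis with a competing thermal rearrangement. In step count, the ether formation by inversion, ester cleavage, acid activation and diazo transfer make the route to A8 about two steps longer than the route to 12.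

Key step: step 9

**Remarks on the chemistry**

- **Assumption on the sense of induction.** In step 7 the (R,R)-ligand is taken to give the (R)-ether from the E-carbonate 10. Should the facial sense be the opposite, the (S,S)-ligand is used and nothing else changes.
- **Change of protecting-group design.** The tertiary alcohol is carried as a triethylsilyl ether and the last step uses acetic acid-buffered Bu4NF. Aryl triisopropylsilyl ethers are slow under acidic fluoride and a tertiary tert-butyldimethylsilyl ether is slow under any fluoride. Unbuffered fluoride would invite opening of ring B.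
- **Check of descriptors.** The CIP analysis gives R for 11, 12, 13 and 14. No structural correction to the key-step pair was needed.

## Route

Step 1
Reactants: 1 2-bromo-1,4-dimethoxybenzene; 2 acetyl chloride
Product: 3 1-(4-bromo-2,5-dimethoxyphenyl)ethan-1-one
Conditions: AlCl3 (1.3 equiv), CH2Cl2, 0 °C to rt
Reagents that add atoms: none
Why: Friedel–Crafts acylation; the acylium ion should enter para to bromine and ortho to a methoxy group, the least hindered activated position, which fixes the 1,2,4,5-pattern of ring A.

Step 2
Reactants: 3 1-(4-bromo-2,5-dimethoxyphenyl)ethan-1-one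
Product: 4 1-(4-bromo-2,5-dihydroxyphenyl)ethan-1-one
Conditions: BBr3 (3 equiv), CH2Cl2, −78 °C to rt; MeOH then H2O
Reagents that add atoms: none
Why: Lewis acid ether cleavage (boron coordinates each methoxy oxygen, bromide removes the methyl group); the ketone and the aryl bromide should be inert.

Step 3
Reactants: 4 1-(4-bromo-2,5-dihydroxyphenyl)ethan-1-one
Product: 5 1-[4-bromo-2-hydroxy-5-(triisopropylsilyloxy)phenyl]ethan-1-one
Conditions: TIPSCl (1.05 equiv), imidazole (2.2 equiv), CH2Cl2, 0 °C to rt
Reagents that add atoms: triisopropylsilyl chloride, CC(C)[Si](Cl)(C(C)C)C(C)C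
Why: Selective O-silylation; the C2 hydroxyl is held in a hydrogen bond to the ketone and is much less nucleophilic, so the bulky silyl chloride should react only at the C5 hydroxyl.

Step 4
Reactants: 6 geraniol; 7 methyl chloroformate
Product: 8 (E)-3,7-dimethylocta-2,6-dien-1-yl methyl carbonate
Conditions: pyridine (2 equiv), CH2Cl2, 0 °C
Reagents that add atoms: none
Why: Acylation of a primary allylic alcohol to the carbonate leaving group; geraniol of high E purity is used because the Z isomer would lead to the other enantiomer in step 7.

Step 5
Reactants: 8 (E)-3,7-dimethylocta-2,6-dien-1-yl methyl carbonate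
Product: 9 (E)-7-hydroxy-3,7-dimethyloct-2-en-1-yl methyl carbonate
Conditions: Co(acac)2 (15 mol%), PhSiH3 (2 equiv), O2 (1 atm), THF, rt; aq. Na2S2O3
Reagents that add atoms: dioxygen, O=O
Why: Mukaiyama hydration; a cobalt hydride transfers a hydrogen atom to C6, the tertiary C7 radical is trapped by O2 and reduced to the alcohol (Markovnikov). The C2=C3 alkene is deactivated by the allylic carbonate and should be left alone.

Step 6
Reactants: 9 (E)-7-hydroxy-3,7-dimethyloct-2-en-1-yl methyl carbonate
Product: 10 (E)-3,7-dimethyl-7-(triethylsilyloxy)oct-2-en-1-yl methyl carbonate
Conditions: TESOTf (1.3 equiv), 2,6-lutidine (2 equiv), CH2Cl2, −78 to 0 °C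
Reagents that add atoms: triethylsilyl trifluoromethanesulfonate, CC[Si](CC)(CC)OS(=O)(=O)C(F)(F)F
Why: Silylation of a tertiary alcohol with a silyl triflate and a hindered base; the ether keeps the chain oxygen from attacking the allylpalladium species of step 7 and can be removed later by fluoride.

Step 7
Reactants: 5 1-[4-bromo-2-hydroxy-5-(triisopropylsilyloxy)phenyl]ethan-1-one; 10 (E)-3,7-dimethyl-7-(triethylsilyloxy)oct-2-en-1-yl methyl carbonate
Product: 11 1-[4-bromo-2-{[(3R)-3,7-dimethyl-7-(triethylsilyloxy)oct-1-en-3-yl]oxy}-5-(triisopropylsilyloxy)phenyl]ethan-1-one
Conditions: Pd2(dba)3·CHCl3 (2 mol%), (R,R)-N,N′-(cyclohexane-1,2-diyl)bis[2-(diphenylphosphino)benzamide] (6 mol%), CH2Cl2 (0.05 M), rt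
Reagents that add atoms: none
Why: Tsuji–Trost asymmetric allylic etherification; zerovalent palladium ionises 10 to a π-allyl complex, and the phenoxide of 5 attacks the more substituted terminus inside the chiral pocket of the diphosphine, which selects the face and sets C2 as R. The decarboxylating leaving group supplies the base, and at room temperature the aryl bromide should not undergo oxidative addition.

Step 8
Reactants: 11 1-[4-bromo-2-{[(3R)-3,7-dimethyl-7-(triethylsilyloxy)oct-1-en-3-yl]oxy}-5-(triisopropylsilyloxy)phenyl]ethan-1-one
Product: 12 tert-butyl({1-[4-bromo-2-{[(3R)-3,7-dimethyl-7-(triethylsilyloxy)oct-1-en-3-yl]oxy}-5-(triisopropylsilyloxy)phenyl]ethenyl}oxy)dimethylsilane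
Conditions: TBSOTf (1.3 equiv), Et3N (2.5 equiv), CH2Cl2, −78 to 0 °C
Reagents that add atoms: tert-butyldimethylsilyl trifluoromethanesulfonate, CC(C)(C)[Si](C)(C)OS(=O)(=O)C(F)(F)F
Why: Soft enolisation of an aryl methyl ketone (O-silylation of the carbonyl, then deprotonation by the amine) gives the 1-silyloxyvinyl arene; excess amine and low temperature keep the silyl triflate from ionising the tertiary allylic ether.

Step 9
Reactants: 12 tert-butyl({1-[4-bromo-2-{[(3R)-3,7-dimethyl-7-(triethylsilyloxy)oct-1-en-3-yl]oxy}-5-(triisopropylsilyloxy)phenyl]ethenyl}oxy)dimethylsilane
Product: 13 (R)-7-bromo-4-(tert-butyldimethylsilyloxy)-2-methyl-2-[4-methyl-4-(triethylsilyloxy)pentyl]-6-(triisopropylsilyloxy)-2H-chromene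
Conditions: (H2IMes)(PCy3)Cl2Ru=CHPh (second-generation Grubbs catalyst, 5–10 mol%), degassed PhMe (0.01 M), 45 °C, Ar sparge, dark
Reagents that add atoms: none
Why: Ring-closing alkene metathesis: after phosphine loss the ruthenium benzylidene exchanges onto the monosubstituted vinyl group at C2, and the new alkylidene at C3 undergoes intramolecular [2+2] cycloaddition with the 1,1-disubstituted silyl enol ether so that C3 bonds to C4. Cycloreversion releases 13 and a ruthenium methylidene, which carries the chain with loss of ethylene. The closest known reaction types are the metathesis of silyl enol ether dienes to cyclic silyl enol ethers and of ortho-alkenylaryl allyl ethers to 2H-chromenes. Ring B closes as a six-membered ring with the new alkene endocyclic (O1, C2, C3, C4, C4a, C8a), helped by the quaternary C2 and the ortho geometry of the arene. No stereocentre is formed, and C2, set in step 7, has no bond made or broken and cannot be reached by alkene migration. The step needs only chemoselectivity: the vinyl group has one alkene partner because the chain alkene was hydrated, the aryl bromide and the three silyl ethers are inert to the carbene, and high dilution disfavours dimerisation. The mild temperature and exclusion of light guard against aromatic Claisen shift of the tertiary allyl aryl ether to C8 and against electrocyclic opening of the 2H-chromene, either of which would destroy the C2 configuration.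

Step 10
Reactants: 13 (R)-7-bromo-4-(tert-butyldimethylsilyloxy)-2-methyl-2-[4-methyl-4-(triethylsilyloxy)pentyl]-6-(triisopropylsilyloxy)-2H-chromene
Product: 14 (R)-7-bromo-6-hydroxy-2-(4-hydroxy-4-methylpentyl)-2-methylchroman-4-one
Conditions: Bu4NF (4 equiv), AcOH (4 equiv), THF, 0 °C to rt
Reagents that add atoms: none
Why: Fluoride-induced cleavage of the enol, aryl and tertiary alkyl silyl ethers; the enolate is protonated at C3 by acetic acid to give the C4 ketone before it can expel O1, and the phenol and tertiary alcohol are freed in the same operation.

## Compound list

1 | 2-bromo-1,4-dimethoxybenzene | COc1ccc(OC)c(Br)c1 | starting material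
2 | acetyl chloride | CC(Cl)=O | starting material
3 | 1-(4-bromo-2,5-dimethoxyphenyl)ethan-1-one | CC(=O)c1cc(OC)c(Br)cc1OC | intermediate
4 | 1-(4-bromo-2,5-dihydroxyphenyl)ethan-1-one | CC(=O)c1cc(O)c(Br)cc1O | intermediate
5 | 1-[4-bromo-2-hydroxy-5-(triisopropylsilyloxy)phenyl]ethan-1-one | CC(=O)c1cc(O[Si](C(C)C)(C(C)C)C(C)C)c(Br)cc1O | intermediate
6 | geraniol, (E)-3,7-dimethylocta-2,6-dien-1-ol | CC(C)=CCC/C(C)=C/CO | starting material
7 | methyl chloroformate | COC(Cl)=O | starting material
8 | (E)-3,7-dimethylocta-2,6-dien-1-yl methyl carbonate | CC(C)=CCC/C(C)=C/COC(=O)OC | intermediate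
9 | (E)-7-hydroxy-3,7-dimethyloct-2-en-1-yl methyl carbonate | CC(C)(O)CCC/C(C)=C/COC(=O)OC | intermediate
10 | (E)-3,7-dimethyl-7-(triethylsilyloxy)oct-2-en-1-yl methyl carbonate | CC[Si](CC)(CC)OC(C)(C)CCC/C(C)=C/COC(=O)OC | intermediate
11 | 1-[4-bromo-2-{[(3R)-3,7-dimethyl-7-(triethylsilyloxy)oct-1-en-3-yl]oxy}-5-(triisopropylsilyloxy)phenyl]ethan-1-one | CC(C)(O[Si](CC)(CC)CC)CCC[C@](Oc1cc(Br)c(O[Si](C(C)C)(C(C)C)C(C)C)cc1C(C)=O)(C)C=C | intermediate
12 | tert-butyl({1-[4-bromo-2-{[(3R)-3,7-dimethyl-7-(triethylsilyloxy)oct-1-en-3-yl]oxy}-5-(triisopropylsilyloxy)phenyl]ethenyl}oxy)dimethylsilane | CC(C)(O[Si](CC)(CC)CC)CCC[C@](Oc1cc(Br)c(O[Si](C(C)C)(C(C)C)C(C)C)cc1C(=C)O[Si](C)(C)C(C)(C)C)(C)C=C | intermediate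
13 | (R)-7-bromo-4-(tert-butyldimethylsilyloxy)-2-methyl-2-[4-methyl-4-(triethylsilyloxy)pentyl]-6-(triisopropylsilyloxy)-2H-chromene | CC(C)(O[Si](CC)(CC)CC)CCC[C@]1(C)C=C(O[Si](C)(C)C(C)(C)C)c2cc(O[Si](C(C)C)(C(C)C)C(C)C)c(Br)cc2O1 | intermediate
14 | (R)-7-bromo-6-hydroxy-2-(4-hydroxy-4-methylpentyl)-2-methylchroman-4-one | CC(C)(O)CCC[C@]1(C)CC(=O)c2cc(O)c(Br)cc2O1 | target

## Step count and least certain steps

Total steps: 10. Longest linear sequence: 7 steps (steps 1–3 or 4–6, then steps 7–10).

**Step 9 (key step).**
- **Risk.** Turnover could stall, because the ruthenium alkylidene must add across a hindered, electron-rich 1,1-disubstituted enol ether flanked by the ortho ether, and the catalyst may decompose first. Heating to force the reaction would start the [3,3] shift of the tertiary allyl aryl ether to C8. The enol ether could also hydrolyse on silica, and light could open the 2H-chromene and erode the C2 configuration.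
- **Fallback.** It sets out from 11 and returns at 14, placing the metathesis on a plain styrene and installing the ketone afterwards. NaBH4 in MeOH at 0 °C would reduce 11 to the 1-arylethanol F1. Burgess reagent in PhMe at 50 °C would dehydrate it to the ortho-vinyl aryl ether F2. The same ruthenium catalyst in CH2Cl2 at 40 °C would close the 2H-chromene F3. Mukaiyama hydration (Co(acac)2, PhSiH3, O2, THF) would place oxygen at the benzylic carbon C4 to give the chroman-4-ol F4. Dess–Martin periodinane would oxidise it to the silyl-protected chroman-4-one F5. Bu4NF with AcOH in THF would then give 14.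

**Step 7.**
- **Risk.** Face and regiochemical control could fall short. The chelated, more acidic phenoxide is a weaker nucleophile and a better leaving group than the phenols usually used, so the branched ether may re-ionise on zerovalent palladium and drift toward the linear ether and toward the racemate.
- **Fallback.** It sets out from 5 and returns at 11, making the nucleophile electron-rich through a redox detour. NaBH4 in MeOH would reduce 5 to the hydroxyethyl phenol F6. The same palladium-catalysed etherification with 10 would give the 1-arylethanol F1, whose aryloxy group is a poor leaving group. Dess–Martin periodinane in CH2Cl2 would oxidise F1 to 11.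

**Step 5.**
- **Risk.** Hydrogen-atom transfer may not discriminate well enough between the two trisubstituted alkenes, and simple reduction of the alkene may compete with oxygen trapping.
- **Fallback.** It sets out from 8 and returns at 9, using polar reactions only. mCPBA (1.0 equiv, CH2Cl2, NaHCO3, 0 °C) would epoxidise the more electron-rich distal alkene to the epoxy carbonate F7. LiAlH4 in THF at 0 °C would deliver hydride to the less substituted epoxide carbon and cleave the carbonate, giving the diol F8. Compound 7 with pyridine at −20 °C would acylate only the primary allylic hydroxyl to give 9.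

**Step 10.**
- **Risk.** The hindered tertiary triethylsilyl ether may cleave incompletely under buffered fluoride. If the buffer is insufficient, enolate-driven opening of ring B and reclosure would lower the enantiomeric purity.
- **Fallback.** It sets out from 13 and returns at 14, separating acid-labile from fluoride-labile groups. Aqueous HCl (1 M) in THF at 0 °C would hydrolyse the enol ether by C-protonation and remove the triethylsilyl group, giving the phenol-protected chromanone F9. A short treatment with Bu4NF and AcOH at 0 °C would then remove the aryl silyl group to give 14.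

## Further compounds

F1 | step 9 | 1-[4-bromo-2-{[(3R)-3,7-dimethyl-7-(triethylsilyloxy)oct-1-en-3-yl]oxy}-5-(triisopropylsilyloxy)phenyl]ethan-1-ol (both carbinol epimers) | CC(C)(O[Si](CC)(CC)CC)CCC[C@](Oc1cc(Br)c(O[Si](C(C)C)(C(C)C)C(C)C)cc1C(C)O)(C)C=C
F2 | step 9 | {[(6R)-6-[5-bromo-2-ethenyl-4-(triisopropylsilyloxy)phenoxy]-2,6-dimethyloct-7-en-2-yl]oxy}triethylsilane | CC(C)(O[Si](CC)(CC)CC)CCC[C@](Oc1cc(Br)c(O[Si](C(C)C)(C(C)C)C(C)C)cc1C=C)(C)C=C
F3 | step 9 | (R)-7-bromo-2-methyl-2-[4-methyl-4-(triethylsilyloxy)pentyl]-6-(triisopropylsilyloxy)-2H-chromene | CC(C)(O[Si](CC)(CC)CC)CCC[C@]1(C)C=Cc2cc(O[Si](C(C)C)(C(C)C)C(C)C)c(Br)cc2O1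
F4 | step 9 | (2R)-7-bromo-2-methyl-2-[4-methyl-4-(triethylsilyloxy)pentyl]-6-(triisopropylsilyloxy)chroman-4-ol (both C4 epimers) | CC(C)(O[Si](CC)(CC)CC)CCC[C@]1(C)CC(O)c2cc(O[Si](C(C)C)(C(C)C)C(C)C)c(Br)cc2O1
F5 | step 9 | (R)-7-bromo-2-methyl-2-[4-methyl-4-(triethylsilyloxy)pentyl]-6-(triisopropylsilyloxy)chroman-4-one (identical with A9) | CC(C)(O[Si](CC)(CC)CC)CCC[C@]1(C)CC(=O)c2cc(O[Si](C(C)C)(C(C)C)C(C)C)c(Br)cc2O1
F6 | step 7 | 5-bromo-2-(1-hydroxyethyl)-4-(triisopropylsilyloxy)phenol (racemic) | CC(O)c1cc(O[Si](C(C)C)(C(C)C)C(C)C)c(Br)cc1O
F7 | step 5 | (E)-5-(3,3-dimethyloxiran-2-yl)-3-methylpent-2-en-1-yl methyl carbonate (racemic) | CC1(C)OC1CC/C(C)=C/COC(=O)OC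
F8 | step 5 | (E)-3,7-dimethyloct-2-ene-1,7-diol | CC(C)(O)CCC/C(C)=C/CO
F9 | step 10 | (R)-7-bromo-2-(4-hydroxy-4-methylpentyl)-2-methyl-6-(triisopropylsilyloxy)chroman-4-one | CC(C)(O)CCC[C@]1(C)CC(=O)c2cc(O[Si](C(C)C)(C(C)C)C(C)C)c(Br)cc2O1
A1 | alternative 1 | (R)-linalool, (3R)-3,7-dimethylocta-1,6-dien-3-ol | CC(C)=CCC[C@@](C)(O)C=C
A2 | alternative 1 | (R)-2-bromo-4-(3-hydroxy-3,7-dimethyloct-6-en-1-yl)phenol | CC(C)=CCC[C@@](C)(O)CCc1ccc(O)c(Br)c1
A3 | alternative 1 | (2R)-7-bromo-2-methyl-2-(4-methylpent-3-en-1-yl)-1-oxaspiro[4.5]deca-6,9-dien-8-one (both spiro epimers) | CC(C)=CCC[C@]1(C)CCC2(O1)C=CC(=O)C(Br)=C2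
A4 | alternative 1 | (R)-7-bromo-2-methyl-2-(4-methylpent-3-en-1-yl)chroman-6-ol | CC(C)=CCC[C@]1(C)CCc2cc(O)c(Br)cc2O1
A5 | alternative 2 | 5-bromo-2-(3-methylbut-3-en-1-yl)-4-(triisopropylsilyloxy)phenol | CC(=C)CCc1cc(O[Si](C(C)C)(C(C)C)C(C)C)c(Br)cc1O
A6 | alternative 2 | but-3-en-2-one | CC(=O)C=C
A7 | alternative 2 | (S,E)-5-[7-bromo-2-methyl-6-(triisopropylsilyloxy)chroman-2-yl]pent-3-en-2-one | CC(=O)/C=C/C[C@]1(C)CCc2cc(O[Si](C(C)C)(C(C)C)C(C)C)c(Br)cc2O1
A8 | alternative 3 | 1-[4-bromo-2-{[(2R)-6-methyl-6-(triethylsilyloxy)heptan-2-yl]oxy}-5-(triisopropylsilyloxy)phenyl]-2-diazoethan-1-one | CC(C)(O[Si](CC)(CC)CC)CCC[C@@H](C)Oc1cc(Br)c(O[Si](C(C)C)(C(C)C)C(C)C)cc1C(=O)C=[N+]=[N-]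
A9 | alternative 3 | (R)-7-bromo-2-methyl-2-[4-methyl-4-(triethylsilyloxy)pentyl]-6-(triisopropylsilyloxy)chroman-4-one | CC(C)(O[Si](CC)(CC)CC)CCC[C@]1(C)CC(=O)c2cc(O[Si](C(C)C)(C(C)C)C(C)C)c(Br)cc2O1
A10 | alternative 3 | diazomethane | C=[N+]=[N-]
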